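At 12 min I looked first at what was left and not at what was made. In the summer run 3.40% of the substrates charged stood unreacted, and in the autumn run 2.40%, so I took the last readings as the end of each run.

common to all: left-handed substrate 0.50 M; right-handed substrate 0.50 M; precatalyst 1 mol%
- summer: partner 2 equiv; racemization catalyst 0.21 mol%; run made earlier
- autumn: partner 2 equiv; racemization catalyst 0.61 mol%; run made earlier
- elm: partner 2.00 equiv; racemization catalyst 0.5 mol%; time 12 min
- alder: partner 2.00 equiv; racemization catalyst 0.15 mol%; time 12 min

- summer (time / min: left-handed product / %, right-handed product / %): 1.00: 45.0, 19.3; 2.00: 51.1, 28.1; 3.00: 54.5, 31.7; 6.00: 55.0, 36.3; 12.0: 57.7, 38.9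
- autumn (time / min: left-handed product / %, right-handed product / %): 1.00: 46.5, 19.9; 3.00: 59.0, 28.4; 6.00: 62.6, 30.2; 8.00: 63.3, 32.4; 12.0: 65.3, 32.3

(readings scatter by 0.5 percentage points)

- the flask that ends with the higher excess of left-handed product over right-handed product in the product, or "neither" when 2 percentage points or less lies between them (elm / alder / neither)
- excess of left-handed product over right-handed product in the product at the end, elm
- excess of left-handed product over right-handed product in the product at the end, alder

- free catalyst is single-handed; left-handed substrate and right-handed substrate are mirror images of each other, charged as a racemate, each of them at the stated concentration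
- an excess is below zero if the other one leads

This is a dynamic kinetic resolution: free catalyst and partner turn both substrates into product, while racemization catalyst turns one substrate into the other. The summer run ended at an excess of 19.5% and the autumn run at 33.8%. The rise was 14 percentage points, and I called it the span gain, the excess won across the 0.4 mol% of racemization catalyst between the two runs.

Then I turned the question round. Elm and alder differ by 0.35 mol%, which is 0.875 of that span. On a straight line in the loading, for the two to count as equal, within 2 points, the span gain would have had to lie at or below 2.3 points. It stood above that, at 6.28 times the value, and its 4 readings put a scatter of about 1 point on it.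

On that straight line through the two runs I reckoned 29.9% for elm, inside the span, and 17.3% for alder, whose loading is less than the summer run's, so that second figure was an extrapolation. The forecast named elm, with 31% and 16%, from "A saturating curve through these points", so it stood higher than my line for elm and lower for alder.

Elm ended at 30.3% and alder at 16.1%, so elm led by 14 points, more than the margin.

    left-handed substrate + racemization catalyst ⇌ right-handed substrate + racemization catalyst, rate k1*[racemization catalyst]*[left-handed substrate] forward; the back reaction follows from the equilibrium constant (k = 2.95 /M/s)
    racemization catalyst → spent catalyst (k = 0.00378 /s)
    partner + free catalyst + left-handed substrate → free catalyst + left-handed product (k = 19.0 /M²/s)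
    partner + free catalyst + right-handed substrate → free catalyst + right-handed product (k = 4.89 /M²/s)
    racemization catalyst ⇌ dormant form (K = 6.60, k = 0.00130 /s)
    partner + precatalyst → free catalyst + spent reagent (k = 0.0538 /M/s)

A neighbouring flask had elm's recipe with 0.2 mol% of racemization catalyst. The span gain put it at 19.1%, and it ended at 18.8%, holding 56.7% left-handed product, 38.7% right-handed product and 4.24% right-handed substrate.

The runs stem from a simulated flask from invented constants; scatter was added.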